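The runs were computed for substances that don't exist.

Count partner, because a closed flask keeps its count: first product holds one, bis adduct two, tris adduct three. Take as the ceiling on bis adduct the partner charged over twice the substrate charged, the amount reached if every partner sat in bis adduct.

| setting | north | flask |
|---|---|---|
| substrate | 0.020 M | 0.020 M |
| partner | 0.030 M | 0.0200 M |
| remark | run made earlier |  |
| time |  | 10 min |

- north (time / min: substrate / %, first product / %): 0.250: 46.4, 16.2; 0.833: 14.9, 5.5; 1.33: 8.8, 2.5; 2.00: 6.0, 1.5; 3.00: 4.6, 0.9

(standard deviation of a reading: 0.3 percentage points)

- amount of substrate at 10 min, in percent of the substrate charged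
- amount of first product at 10 min, in percent of the substrate charged
- amount of bis adduct at 10 min, in percent of the substrate charged
- amount of tris adduct at 10 min, in percent of the substrate charged

- a reading or a percentage of bis adduct counts all its forms, free or not

Now climb the time scales of the north run, fastest first. Read the early half-life of substrate from its first reading, taken as one exponential:

early half-life = 0.226 min

First product stands at 0.349 of substrate at 0.250 min and at 0.196 at 3.00 min, so it falls along with substrate. Read the late half-life from the last two readings:

late half-life = 2.61 min

That is slower than the early one, so the fall of substrate slows down in the north run. Put the count on the last rung. At 3.00 min the north run has lost this much from substrate and first product together: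

lost = 94.5%, north ceiling = 75.0%

So, as read, at least about 20 percentage points of the substrate charged sits in something that is neither bis adduct nor tris adduct.

Turn to the flask. Its 10 min outlasts the late half-life, and partner is the limiting reagent for bis adduct:

ceiling = 50.0%

Commit to bis adduct below that. The forecast differs from this reckoning on bis adduct, giving 13% substrate, 3% first product, 72% bis adduct and 12% tris adduct, with the remark that “the partner must deliver more than assumed, or something else is happening”.

The flask gives 8.22% substrate, 0.184% first product, 21.3% bis adduct with crystals counted, and 1.57% tris adduct.

    substrate + partner → first product (k = 1.70 M⁻¹ s⁻¹)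
    partner + first product → bis adduct (k = 3.20 M⁻¹ s⁻¹)
    partner + bis adduct → tris adduct (k = 0.160 M⁻¹ s⁻¹)
    substrate ⇌ dormant form (K = 2.20, k = 0.0120 s⁻¹)
    crystals ⇌ bis adduct, rate k5*(cs5 - [bis adduct]) while solid is left; crystals form when [bis adduct] > cs5 (solubility = 1.20 mM, k = 0.180 s⁻¹)
    first product → side product (k = 0.0510 s⁻¹)

Bis adduct thus reaches 0.426 of the ceiling, and side product stands at 49.2% at 10.0 min. Use the ceiling once more on the same flask charged with 0.012 M partner: it comes to 30.0%, and that flask holds 9.56% bis adduct, 0.319 of its ceiling.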